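**Plan**
- Retrosynthetic cuts, in order: the three aryl O–CH2OMe bonds; the carbinol C–H bond (back to a ketone); both carbon–carbon bonds of the carbinol carbon at once (CH2–CO and CO–C(CH3)=CH2, that carbon being carbon monoxide); the C8–CH2 bond; the C8–iodine bond.
- Enabling feature: the carbinol carbon C2'' is flanked only by the benzylic CH2 (C1'') on C8 of ring A and by the sp2 carbon C3'' of the isopropenyl group. As a ketone it is therefore a CO unit between a flavon-8-ylmethyl halide and an isopropenyl–metal reagent.
- Forward: rings A, B and C are bought together as apigenin, so no ring is formed. The chain is joined as C8–CH2 (hydroxymethyl Stille coupling), then CH2–C(=O)–C(CH3)=CH2 in one carbonylative Stille coupling.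
- Stereochemistry: the only stereocentre, (R) at C2'', is set by Corey–Bakshi–Shibata reduction of the enone with the (S)-oxazaborolidine (reagent control). The closing acid methanolysis of the acetals does not involve it.

Key step: step 5

Remark: once the 5-oxygen is alkylated, electrophilic iodination of ring A is assumed to go to C8 (para to the 5-oxygen) and not to C6, as is general for 5,7-dialkoxyflavones.

**Step 1**
Reactants: 1 apigenin (5,7,4'-trihydroxyflavone)
Product: 2 5,7,4'-tris(methoxymethoxy)flavone
Conditions: NaH (4 equiv), MOMCl (4 equiv), DMF, 0 → 25 °C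
Reagents that add atoms: chloromethyl methyl ether, COCCl
Why: Williamson-type O-alkylation of the three sodium phenoxides by the α-chloro ether, with excess NaH in DMF chosen so that the chelated, least nucleophilic 5-hydroxyl is also etherified.

**Step 2**
Reactants: 2 5,7,4'-tris(methoxymethoxy)flavone
Product: 3 8-iodo-5,7,4'-tris(methoxymethoxy)flavone
Conditions: NIS (1.1 equiv), DMF, 25 °C, dark
Reagents that add atoms: N-iodosuccinimide, O=C1CCC(=O)N1I
Why: Electrophilic aromatic iodination, which in 5,7-dialkoxyflavones goes to C8 of ring A (para to the 5-oxygen, ortho to the 7-oxygen and the ring oxygen, less crowded than C6), while neutral NIS spares the acid-labile acetals and the deactivated ring B does not compete.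

**Step 3**
Reactants: 3 8-iodo-5,7,4'-tris(methoxymethoxy)flavone; 4 (tributylstannyl)methanol
Product: 5 8-(hydroxymethyl)-5,7,4'-tris(methoxymethoxy)flavone
Conditions: Pd(PPh3)4 (10 mol %), 1,4-dioxane, 90 °C
Reagents that add atoms: none
Why: Migita–Kosugi–Stille coupling of the aryl iodide in which the oxygen-bearing CH2 group of 4 is transferred from tin in preference to butyl, a known hydroxymethylation of aryl halides to which the acetals and the pyranone are inert.

**Step 4**
Reactants: 5 8-(hydroxymethyl)-5,7,4'-tris(methoxymethoxy)flavone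
Product: 7 8-(chloromethyl)-5,7,4'-tris(methoxymethoxy)flavone, via benzylic mesylate 6 (not isolated)
Conditions: MsCl, Et3N, LiCl, THF–DMF, 0 → 25 °C
Reagents that add atoms: lithium chloride, [Li+].[Cl-]; methanesulfonyl chloride, CS(=O)(=O)Cl (its sulfonyl group appears in 6 only, its chloride joins the chloride supplied by LiCl)
Why: O-Sulfonylation of the primary benzylic alcohol and SN2 displacement of the mesylate by chloride in the same flask under basic conditions that keep the acetals; 7 is a reactive 2,4,6-trioxygenated benzylic chloride and is taken into step 5 without storage.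

**Step 5**
Reactants: 7 8-(chloromethyl)-5,7,4'-tris(methoxymethoxy)flavone; 8 carbon monoxide; 9 tributyl(prop-1-en-2-yl)stannane
Product: 10 8-(3-methyl-2-oxobut-3-en-1-yl)-5,7,4'-tris(methoxymethoxy)flavone
Conditions: Pd(PPh3)4 (5 mol %), CO (3 atm), THF, 50 °C
Reagents that add atoms: none
Why: Zerovalent palladium inserts into the benzylic carbon–chlorine bond of 7 to give a benzyl complex of divalent palladium that has no β-hydrogen, CO inserts into the benzyl–palladium bond to form the arylacetyl complex, the isopropenyl group passes from tin to palladium, and reductive elimination releases enone 10 and returns zerovalent palladium. The closest known reaction type is the Stille carbonylative three-component coupling of benzylic halides with alkenylstannanes to give benzyl alkenyl ketones. No ring is closed and no stereocentre is formed, so no mode of closure and no stereocontrol element is involved. The selectivity needed is CO insertion ahead of transmetalation, so that benzyl and isopropenyl are not joined directly; it should be secured by the high migratory aptitude of the sp3 benzyl group on palladium, by the CO overpressure and by the slow transmetalation of the α-branched alkenylstannane. Chemoselectivity rests on the substrate: the benzylic chloride is its only carbon–halogen bond, the sp2 isopropenyl group leaves tin far faster than butyl, and the neutral medium leaves the three acetals, the pyranone and the sensitive enone untouched.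

**Step 6**
Reactants: 10 8-(3-methyl-2-oxobut-3-en-1-yl)-5,7,4'-tris(methoxymethoxy)flavone
Product: 11 8-[(2R)-2-hydroxy-3-methylbut-3-en-1-yl]-5,7,4'-tris(methoxymethoxy)flavone
Conditions: (S)-1-butyl-3,3-diphenyltetrahydro-1H,3H-pyrrolo[1,2-c][1,3,2]oxazaborole (0.3 equiv), catecholborane (1.8 equiv), toluene, −78 °C; then pH 7 buffer
Reagents that add atoms: none
Why: Corey–Bakshi–Shibata reduction in which the ketone binds the ring boron of the (S)-oxazaborolidine anti to its larger, α-branched isopropenyl group and hydride passes from the nitrogen-bound borane through a six-membered transition state to the face that gives the (R)-carbinol (the sense in which acetophenone gives (R)-1-phenylethanol, isopropenyl taking the place of phenyl and the CH2 that of methyl), while catecholborane at −78 °C should neither hydroborate the 1,1-disubstituted alkene nor reduce the vinylogous-ester carbonyl of the pyranone.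

**Step 7**
Reactants: 11 8-[(2R)-2-hydroxy-3-methylbut-3-en-1-yl]-5,7,4'-tris(methoxymethoxy)flavone
Product: 12 8-[(2R)-2-hydroxy-3-methylbut-3-en-1-yl]-5,7,4'-trihydroxyflavone (target)
Conditions: HCl (1.25 M in MeOH), THF, 0 → 25 °C
Reagents that add atoms: none
Why: Acid-catalysed transacetalisation of the three aryl methoxymethyl ethers with methanol at ambient temperature, conditions under which prenyl-type alkenes of flavonoids are expected to persist and the non-benzylic carbinol, whose allyl cation is not stabilised, should not ionise.

**Compound list**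
1 | apigenin; 5,7-dihydroxy-2-(4-hydroxyphenyl)-4H-chromen-4-one | O=c1cc(-c2ccc(O)cc2)oc2cc(O)cc(O)c12 | starting material
2 | 5,7,4'-tris(methoxymethoxy)flavone; 5,7-bis(methoxymethoxy)-2-[4-(methoxymethoxy)phenyl]-4H-chromen-4-one | COCOc1cc(OCOC)c2c(=O)cc(-c3ccc(OCOC)cc3)oc2c1 | intermediate
3 | 8-iodo-5,7,4'-tris(methoxymethoxy)flavone | Ic1c(OCOC)cc(OCOC)c2c(=O)cc(-c3ccc(OCOC)cc3)oc12 | intermediate
4 | (tributylstannyl)methanol | OC[Sn](CCCC)(CCCC)CCCC | starting material
5 | 8-(hydroxymethyl)-5,7,4'-tris(methoxymethoxy)flavone | OCc1c(OCOC)cc(OCOC)c2c(=O)cc(-c3ccc(OCOC)cc3)oc12 | intermediate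
6 | 8-[(methanesulfonyloxy)methyl]-5,7,4'-tris(methoxymethoxy)flavone (formed in the flask, not isolated) | CS(=O)(=O)OCc1c(OCOC)cc(OCOC)c2c(=O)cc(-c3ccc(OCOC)cc3)oc12 | intermediate
7 | 8-(chloromethyl)-5,7,4'-tris(methoxymethoxy)flavone | ClCc1c(OCOC)cc(OCOC)c2c(=O)cc(-c3ccc(OCOC)cc3)oc12 | intermediate
8 | carbon monoxide | [C-]#[O+] | starting material
9 | tributyl(prop-1-en-2-yl)stannane | C=C(C)[Sn](CCCC)(CCCC)CCCC | starting material
10 | 8-(3-methyl-2-oxobut-3-en-1-yl)-5,7,4'-tris(methoxymethoxy)flavone | C=C(C)C(=O)Cc1c(OCOC)cc(OCOC)c2c(=O)cc(-c3ccc(OCOC)cc3)oc12 | intermediate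
11 | 8-[(2R)-2-hydroxy-3-methylbut-3-en-1-yl]-5,7,4'-tris(methoxymethoxy)flavone | C=C(C)[C@H](O)Cc1c(OCOC)cc(OCOC)c2c(=O)cc(-c3ccc(OCOC)cc3)oc12 | intermediate
12 | 5,7-dihydroxy-8-[(2R)-2-hydroxy-3-methylbut-3-en-1-yl]-2-(4-hydroxyphenyl)-4H-chromen-4-one | C=C(C)[C@H](O)Cc1c(O)cc(O)c2c(=O)cc(-c3ccc(O)cc3)oc12 | target

**Step count and risks**
Total step count: 7. Longest linear sequence: 7 steps (1 → 12).

Step 5 (carbonylative coupling). What may go wrong: transmetalation may overtake CO insertion, so that benzyl and isopropenyl are joined without the carbonyl. The electron-rich benzylic chloride may also ionise, with participation of the neighbouring acetal oxygen, before palladium inserts, or the enone may oligomerise under the reaction conditions. The fallback sets out from iodide 3 and comes back at enone 10. Stille coupling of 3 with tributyl(3-methylbut-2-en-1-yl)stannane (Pd(PPh3)4, DMF, 90 °C) would give 8-(3-methylbut-2-en-1-yl)-5,7,4'-tris(methoxymethoxy)flavone F1. A Schenck ene reaction with singlet oxygen (O2, visible light, 5,10,15,20-tetraphenylporphyrin, CH2Cl2, 0 °C) would move the double bond to the chain terminus and give racemic 8-(2-hydroperoxy-3-methylbut-3-en-1-yl)-5,7,4'-tris(methoxymethoxy)flavone F2. Ac2O, pyridine and 4-(dimethylamino)pyridine would acylate it to 8-[2-(acetylperoxy)-3-methylbut-3-en-1-yl]-5,7,4'-tris(methoxymethoxy)flavone F3, which loses acetic acid in a Kornblum–DeLaMare elimination to give 10. The ketone oxygen then comes from O2 instead of CO, and steps 3 and 4 are not needed.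

Step 6 (enantioselective reduction). What may go wrong: facial selectivity may be poor if the catalyst does not distinguish the isopropenyl group clearly from the flavonylmethyl group. The catalyst may also be held by the more basic pyranone carbonyl, or hydride may be delivered in conjugate fashion to the enone. The fallback sets out from 10 and comes back at 11. Luche reduction (NaBH4, CeCl3·7H2O, MeOH, −40 °C) would give racemic 8-(2-hydroxy-3-methylbut-3-en-1-yl)-5,7,4'-tris(methoxymethoxy)flavone F4. A Sharpless kinetic resolution (Ti(OiPr)4, diisopropyl (2R,3R)-tartrate, tert-butyl hydroperoxide (0.6 equiv), 4 Å molecular sieves, CH2Cl2, −20 °C) would then epoxidise the (S)-enantiomer to 8-{(2S)-2-hydroxy-2-[(2R)-2-methyloxiran-2-yl]ethyl}-5,7,4'-tris(methoxymethoxy)flavone F5 and leave the (R)-alcohol 11, to be separated by chromatography. At most half of the material can be kept this way.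

Step 7 (removal of the acetals). What may go wrong: under Brønsted acid the freed 7-hydroxyl may add to the protonated isopropenyl group or to the ionised allylic position (ring closure onto ring A). Methanol may also add to the alkene, or ionisation of the allylic alcohol may erode the stereocentre. The fallback sets out from 11 and comes back at 12. Exchange of the acetals for silyl ethers with Et3SiOTf and 2,2'-bipyridyl (CH3CN, 0 °C), which also silylates the carbinol, would give 8-[(2R)-3-methyl-2-(triethylsilyloxy)but-3-en-1-yl]-5,7,4'-tris(triethylsilyloxy)flavone F6 without free protic acid. Bu4NF buffered with AcOH (THF, 0 °C) would then remove the four silyl groups to give 12.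

**Further compounds**
F1 | step 5 | 8-(3-methylbut-2-en-1-yl)-5,7,4'-tris(methoxymethoxy)flavone | CC(C)=CCc1c(OCOC)cc(OCOC)c2c(=O)cc(-c3ccc(OCOC)cc3)oc12
F2 | step 5 | racemic 8-(2-hydroperoxy-3-methylbut-3-en-1-yl)-5,7,4'-tris(methoxymethoxy)flavone | C=C(C)C(OO)Cc1c(OCOC)cc(OCOC)c2c(=O)cc(-c3ccc(OCOC)cc3)oc12
F3 | step 5 | racemic 8-[2-(acetylperoxy)-3-methylbut-3-en-1-yl]-5,7,4'-tris(methoxymethoxy)flavone | C=C(C)C(OOC(C)=O)Cc1c(OCOC)cc(OCOC)c2c(=O)cc(-c3ccc(OCOC)cc3)oc12
F4 | step 6 | racemic 8-(2-hydroxy-3-methylbut-3-en-1-yl)-5,7,4'-tris(methoxymethoxy)flavone | C=C(C)C(O)Cc1c(OCOC)cc(OCOC)c2c(=O)cc(-c3ccc(OCOC)cc3)oc12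
F5 | step 6 | 8-{(2S)-2-hydroxy-2-[(2R)-2-methyloxiran-2-yl]ethyl}-5,7,4'-tris(methoxymethoxy)flavone | C[C@@]1(CO1)[C@@H](O)Cc1c(OCOC)cc(OCOC)c2c(=O)cc(-c3ccc(OCOC)cc3)oc12
F6 | step 7 | 8-[(2R)-3-methyl-2-(triethylsilyloxy)but-3-en-1-yl]-5,7,4'-tris(triethylsilyloxy)flavone | C=C(C)[C@H](O[Si](CC)(CC)CC)Cc1c(O[Si](CC)(CC)CC)cc(O[Si](CC)(CC)CC)c2c(=O)cc(-c3ccc(O[Si](CC)(CC)CC)cc3)oc12
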